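**Plan**

Locants used throughout: C1 = CH(OBz) next to the quaternary carbon, C2=C3 = alkene, C4 = CH(OBz), C5 = CH(OH), C6 = C(OH), C7 = CH2OH.
Cuts: first the C7 silyl ether and the C5–H bond (C5 back to a ketone), then the ring bond C1–C6 by a retro-acyloin shift that ties C1 to C5 instead. This is possible because C6 is a tertiary carbinol beside carbinol C5: the C5-keto form is an α-ketol whose isomeric ketol is a mirror-symmetric cyclopentene with C1 and C4 as equivalent CH(OBz) arms and C6–C7 as a glycoloyl side chain.
The meso cyclopentene is taken apart at the two benzoate C–O bonds, at the side-chain C=O and tertiary C–O bonds (spiro-epoxide of an exocyclic alkene), at the two ring C–O bonds (singlet oxygen) and at the exocyclic C=C bond (fulvene from cyclopentadiene and a silyloxyacetaldehyde).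
Forward: the five-membered ring is bought, the two-carbon chain is attached by fulvene condensation, the ring is oxygenated on one face, and the six-membered ring arises last by one-carbon ring expansion.
Stereochemistry: singlet oxygen and a hydroxyl-directed epoxidation give the all-cis meso array; a chiral copper bis(oxazoline) Lewis acid decides which enantiotopic arm migrates (C1 and C4 absolute, C6 relative to C1 through the chelate); hydroxyl-directed hydride delivery sets C5.

Key step: step 6

Remark: cyclopentadiene 1 is the monomer obtained by routine cracking of the commercial dimer just before use; the cracking is not counted as a step.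
Remark: the sense of induction of the ligand in step 6 cannot be predicted with certainty; one calibration run settles which enantiomer is used.
Remark: compounds 4, 5, 6, 8 and 9 are racemic (one enantiomer drawn); both enantiomers converge on meso 10.

**Route**

Step 1
Reactants: 1 cyclopentadiene; 2 (tert-butyldimethylsilyloxy)acetaldehyde
Product: 3 6-[(tert-butyldimethylsilyloxy)methyl]fulvene
Conditions: pyrrolidine (10 mol %), MeOH/H2O, rt
Reagents that add atoms: none
Why: pyrrolidine-catalysed fulvene condensation (iminium activation of the aldehyde, attack of cyclopentadienide, loss of the amine), a standard reaction of aliphatic aldehydes to which the silyl ether is inert.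

Step 2
Reactants: 3 6-[(tert-butyldimethylsilyloxy)methyl]fulvene
Product: 5 racemic cis-2-[2-(tert-butyldimethylsilyloxy)ethylidene]cyclopent-4-ene-1,3-diol, via fulvene endoperoxide 4 (not isolated)
Conditions: O2, hν, 5,10,15,20-tetraphenylporphyrin (cat.), CH2Cl2, −78 °C; then thiourea, MeOH, −78 °C → rt
Reagents that add atoms: dioxygen O=O
Why: [4+2] cycloaddition of singlet oxygen across the ring diene of the fulvene followed by thiourea reduction of the O–O bond at low temperature, before the labile endoperoxide can rearrange; both C–O bonds form on one face, so the diol is cis.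

Step 3
Reactants: 5 racemic cis-2-[2-(tert-butyldimethylsilyloxy)ethylidene]cyclopent-4-ene-1,3-diol
Product: 6 racemic 2-[(tert-butyldimethylsilyloxy)methyl]-1-oxaspiro[2.4]hept-5-ene-4,7-diol with the epoxide oxygen cis to both hydroxyls
Conditions: VO(acac)2 (cat.), tBuOOH, CH2Cl2, 0 °C
Reagents that add atoms: tert-butyl hydroperoxide CC(C)(C)OO
Why: hydroxyl-directed vanadium-catalysed epoxidation of an allylic alcohol, in which the peroxo-vanadate bound to either cis-hydroxyl delivers oxygen to the hydroxyl face (spiro carbon: oxygen cis to both carbinol oxygens; side-chain CH fixed by syn addition to the single alkene geometry), and the electron-richer trisubstituted exocyclic alkene, at the smaller O–C–C=C dihedral angle, should react ahead of the ring alkene.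

Step 4
Reactants: 6 spiro-epoxy diol; 7 benzoyl chloride (two equivalents, one per hydroxyl)
Product: 8 racemic 4,7-dibenzoate of spiro-epoxy diol 6
Conditions: BzCl (2.4 equiv), pyridine, 4-(dimethylamino)pyridine (cat.), CH2Cl2, 0 °C → rt
Reagents that add atoms: benzoyl chloride O=C(Cl)c1ccccc1
Why: nucleophile-catalysed acylation in which each of the two secondary allylic alcohols takes up one molecule of benzoyl chloride, so two equivalents of 7 are consumed, while the epoxide, the silyl ether and every stereocentre stay untouched.

Step 5
Reactants: 8 spiro-epoxide dibenzoate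
Product: 10 meso all-cis 2-hydroxy-2-[(tert-butyldimethylsilyloxy)acetyl]cyclopent-4-ene-1,3-diyl dibenzoate, via alkoxysulfonium triflate 9 (not isolated)
Conditions: DMSO, TfOH, CH2Cl2, −20 °C → rt; then iPr2NEt, 0 °C
Reagents that add atoms: dimethyl sulfoxide CS(C)=O
Why: Kornblum-type oxidative opening of an epoxide, in which DMSO should attack the protonated epoxide at the side-chain carbon (the spiro carbon is fully substituted and flanked by two electron-withdrawing CH(OBz) groups) and the base collapses the alkoxysulfonium salt to the ketone; the tertiary C–O bond is never broken, so the hydroxyl stays cis to both benzoates and loss of the side-chain stereocentre makes the product meso.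

Step 6
Reactants: 10 meso all-cis 2-hydroxy-2-[(tert-butyldimethylsilyloxy)acetyl]cyclopent-4-ene-1,3-diyl dibenzoate
Product: 11 (1S,4R,6S)-6-[(tert-butyldimethylsilyloxy)methyl]-6-hydroxy-5-oxocyclohex-2-ene-1,4-diyl dibenzoate (locants of the plan)
Conditions: Cu(OTf)2 (10 mol %), 2,2'-(propane-2,2-diyl)bis(4-tert-butyl-4,5-dihydrooxazole) [tBu-box, 11 mol %, the enantiomer that furnishes (1S,4R,6S)-11], 4 Å MS, CH2Cl2, rt
Reagents that add atoms: none
Why: Proposed new method: divalent copper carrying the bis(oxazoline) chelates the tertiary hydroxyl and the side-chain carbonyl oxygen of 10 in a five-membered ring, which holds the O–C–C=O unit syn-planar and places the two ring C–C bonds of the carbinol carbon above and below that plane, so that one of them shifts with its electron pair to the carbonyl carbon while the old carbinol becomes the C5 ketone (1,2-acyloin shift). The closest known reaction type is the Lewis-acid-promoted α-ketol ring expansion of 1-acylcycloalkanols (steroid D-homoannulation) and its catalytic enantioselective variants, which so far select carbonyl faces and not enantiotopic migrating groups. The six-membered ring is not closed end to end but arises by one-carbon enlargement of the cyclopentene, the former side-chain carbonyl carbon being inserted between C1 and C5 as C6 (new bond C1–C6). C1 and C4 keep their configuration (migration with retention) and become defined in the absolute sense because the tert-butyl groups of the chosen ligand enantiomer should leave only one of the two enantiotopic CH(OBz) arms (the S-configured one) an unhindered path to the carbonyl carbon, while C6 is set relative to C1 by the syn chelate, which places the new hydroxyl on the face of the C1 benzoate. The step needs enantiotopic-group selection and a kinetic stop at 11: the mirror-symmetric all-cis array makes the two arms differ only in their relation to the ligand, relief of cyclopentene strain drives the isomerisation, and the poorly migrating silyloxymethyl group should keep 11 from shifting further.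

Step 7
Reactants: 11 ring-expanded ketone
Product: 12 (1S,4R,5S,6R)-6-[(tert-butyldimethylsilyloxy)methyl]-5,6-dihydroxycyclohex-2-ene-1,4-diyl dibenzoate (locants of the plan)
Conditions: Me4NBH(OAc)3, MeCN/AcOH, −30 → 0 °C
Reagents that add atoms: none
Why: Evans–Saksena-type hydroxyl-directed reduction, in which the C6 hydroxyl exchanges onto boron and hydride is delivered internally to the C5 carbonyl face on which that hydroxyl sits, so the new C5 hydroxyl is trans to it and to the C4 benzoate; the acidic medium avoids enolisation at C4 and benzoyl migration, and the silyl group keeps the C7 oxygen from directing hydride to the other face.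

Step 8
Reactants: 12 silyl-protected trans-5,6-diol
Product: 13 (1S,4R,5S,6R)-5,6-dihydroxy-6-(hydroxymethyl)cyclohex-2-ene-1,4-diyl dibenzoate (locants of the plan; the target)
Conditions: HF·pyridine, pyridine, THF, 0 °C → rt
Reagents that add atoms: none
Why: fluoride-mediated cleavage of the primary silyl ether (Si–F bond formation) in a buffered acidic medium in which the benzoates should neither cleave nor migrate to the freed primary hydroxyl; no stereocentre is involved.

**Compound list**

1 | cyclopenta-1,3-diene | C1=CCC=C1 | starting material
2 | (tert-butyldimethylsilyloxy)acetaldehyde | O=CCO[Si](C)(C)C(C)(C)C | starting material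
3 | 6-[(tert-butyldimethylsilyloxy)methyl]fulvene | C(=C1C=CC=C1)CO[Si](C)(C)C(C)(C)C | intermediate
4 | 7-[2-(tert-butyldimethylsilyloxy)ethylidene]-2,3-dioxabicyclo[2.2.1]hept-5-ene (racemic, not isolated) | O1[C@@H]2C=C[C@H](O1)/C2=C/CO[Si](C)(C)C(C)(C)C | intermediate
5 | cis-2-[2-(tert-butyldimethylsilyloxy)ethylidene]cyclopent-4-ene-1,3-diol (racemic) | O[C@@H]1C=C[C@H](O)/C1=C/CO[Si](C)(C)C(C)(C)C | intermediate
6 | 2-[(tert-butyldimethylsilyloxy)methyl]-1-oxaspiro[2.4]hept-5-ene-4,7-diol, epoxide oxygen cis to both hydroxyls (racemic) | O[C@@H]1C=C[C@H](O)[C@]12O[C@@H]2CO[Si](C)(C)C(C)(C)C | intermediate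
7 | benzoyl chloride | O=C(Cl)c1ccccc1 | starting material
8 | 4,7-dibenzoate of 6 (racemic) | O=C(O[C@@H]1C=C[C@H](OC(=O)c2ccccc2)[C@]12O[C@@H]2CO[Si](C)(C)C(C)(C)C)c1ccccc1 | intermediate
9 | {1-[all-cis-2,5-bis(benzoyloxy)-1-hydroxycyclopent-3-en-1-yl]-2-(tert-butyldimethylsilyloxy)ethoxy}dimethylsulfonium triflate (racemic, not isolated) | O=C(O[C@@H]1C=C[C@H](OC(=O)c2ccccc2)[C@@]1(O)[C@@H](O[S+](C)C)CO[Si](C)(C)C(C)(C)C)c1ccccc1.[O-]S(=O)(=O)C(F)(F)F | intermediate
10 | meso all-cis 2-hydroxy-2-[(tert-butyldimethylsilyloxy)acetyl]cyclopent-4-ene-1,3-diyl dibenzoate (tertiary hydroxyl and both benzoates on one face) | O[C@@]1(C(=O)CO[Si](C)(C)C(C)(C)C)[C@@H](OC(=O)c2ccccc2)C=C[C@H]1OC(=O)c1ccccc1 | intermediate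
11 | (1S,4R,6S)-6-[(tert-butyldimethylsilyloxy)methyl]-6-hydroxy-5-oxocyclohex-2-ene-1,4-diyl dibenzoate (both benzoates and the C6 hydroxyl on one face) | O=C(O[C@H]1C=C[C@@H](OC(=O)c2ccccc2)C(=O)[C@]1(O)CO[Si](C)(C)C(C)(C)C)c1ccccc1 | intermediate
12 | (1S,4R,5S,6R)-6-[(tert-butyldimethylsilyloxy)methyl]-5,6-dihydroxycyclohex-2-ene-1,4-diyl dibenzoate (C5 hydroxyl trans to the C6 hydroxyl and to the C4 benzoate) | O=C(O[C@H]1C=C[C@@H](OC(=O)c2ccccc2)[C@H](O)[C@]1(O)CO[Si](C)(C)C(C)(C)C)c1ccccc1 | intermediate
13 | (1S,4R,5S,6R)-5,6-dihydroxy-6-(hydroxymethyl)cyclohex-2-ene-1,4-diyl dibenzoate | O=C(O[C@H]1C=C[C@@H](OC(=O)c2ccccc2)[C@H](O)[C@]1(O)CO)c1ccccc1 | target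

**Count and risks**

Total: 8 steps. Longest linear sequence: 8 steps (1 and 2 to 13).

Step 6 (riskiest). The ligand may discriminate poorly between the two enantiotopic arms. The new ketol may also bind copper and stop turnover, or a slow onward shift of the silyloxymethyl group may erode enantiopurity. Fallback with known chemistry: from 10 the ring expansion is run under the same chelation control but without chiral information, with Cu(OTf)2 and 2,2'-bipyridine in CH2Cl2. This should give 11 as the racemate, that is together with the (1R,4S,6R)-enantiomer of the ring-expanded ketone F1. The two are separated by preparative chromatography on a chiral stationary phase such as amylose tris(3,5-dimethylphenylcarbamate), and the route is rejoined at 11.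

Step 5. The sulfoxide may open the activated epoxide at the spiro carbon instead of the side-chain carbon, or the strong acid may strip the silyl ether. Fallback: from epoxy diol 6, before benzoylation, Ti(OiPr)4 and thiophenol in CH2Cl2 open the 2,3-epoxy alcohol at the distal side-chain carbon under chelation control and without protic acid. This gives the all-cis 2-[2-(tert-butyldimethylsilyloxy)-1-(phenylsulfanyl)ethyl]cyclopent-4-ene-1,2,3-triol F2. Two equivalents of benzoyl chloride 7 with pyridine esterify the two secondary ring hydroxyls to the sulfide dibenzoate F3. N-Chlorosuccinimide in CH2Cl2 converts the sulfide into the α-chloro sulfide F4, which is hydrolysed in the same flask with aqueous NaHCO3/MeCN to the ketone. The route is rejoined at 10.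

Step 3. Hydroxyl-directed epoxidation of the ring alkene, or over-oxidation to the bis-epoxide, may compete with epoxidation of the exocyclic alkene. Fallback: from diol 5, N-bromosuccinimide in aqueous THF should form the bromonium ion on the more electron-rich exocyclic alkene, on the face away from the two hydroxyls, with no directing effect involved. Anti addition of water gives the all-cis 2-[1-bromo-2-(tert-butyldimethylsilyloxy)ethyl]cyclopent-4-ene-1,2,3-triol F5; the regioisomeric bromohydrin would lead to the same epoxide. K2CO3 in MeOH closes the ring with inversion at the bromide carbon, which places the epoxide oxygen on the hydroxyl face, and the route is rejoined at 6.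

**Further compounds**

F1 | step 6 | (1R,4S,6R)-6-[(tert-butyldimethylsilyloxy)methyl]-6-hydroxy-5-oxocyclohex-2-ene-1,4-diyl dibenzoate (enantiomer of 11) | O=C(O[C@@H]1C=C[C@H](OC(=O)c2ccccc2)C(=O)[C@@]1(O)CO[Si](C)(C)C(C)(C)C)c1ccccc1
F2 | step 5 | all-cis 2-[2-(tert-butyldimethylsilyloxy)-1-(phenylsulfanyl)ethyl]cyclopent-4-ene-1,2,3-triol (racemic) | O[C@@H]1C=C[C@H](O)[C@@]1(O)[C@@H](Sc2ccccc2)CO[Si](C)(C)C(C)(C)C
F3 | step 5 | all-cis 2-hydroxy-2-[2-(tert-butyldimethylsilyloxy)-1-(phenylsulfanyl)ethyl]cyclopent-4-ene-1,3-diyl dibenzoate (racemic) | O=C(O[C@@H]1C=C[C@H](OC(=O)c2ccccc2)[C@@]1(O)[C@@H](Sc2ccccc2)CO[Si](C)(C)C(C)(C)C)c1ccccc1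
F4 | step 5 | all-cis 2-[1-chloro-2-(tert-butyldimethylsilyloxy)-1-(phenylsulfanyl)ethyl]-2-hydroxycyclopent-4-ene-1,3-diyl dibenzoate (epimers at the chlorinated carbon, not isolated) | O=C(O[C@@H]1C=C[C@H](OC(=O)c2ccccc2)[C@@]1(O)C(Cl)(Sc2ccccc2)CO[Si](C)(C)C(C)(C)C)c1ccccc1
F5 | step 3 | all-cis 2-[1-bromo-2-(tert-butyldimethylsilyloxy)ethyl]cyclopent-4-ene-1,2,3-triol (racemic) | O[C@@H]1C=C[C@H](O)[C@@]1(O)[C@@H](Br)CO[Si](C)(C)C(C)(C)C
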